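Both prenyl groups are disconnected at C1''–C2''. The feature exploited is that C6 and C8 of ring A both lie ortho to the C7 hydroxyl. C6 is also ortho to the C5 hydroxyl, whereas the other neighbour of C8 is C8a–O1. A CH2–X group on either carbon can therefore ionise to an ortho-quinone methide whose terminal carbon is the future C1''. In one operation the key step exchanges two benzylic dimethylamino groups for boron-delivered isobutenyl groups. This forms both C–C bonds and gives the unprotected target directly. The precursor is kaempferol carrying CH2NMe2 at C6 and at C8, with all four hydroxyls free. It is made in a single Mannich step from commercial kaempferol and bis(dimethylamino)methane.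

Key step: step 2

Remark on the structure: C8 has only one phenolic neighbour (O7), so its methide can form only across C7–O. The C6 methide can form across C7–O or C5–O. Because both sites share O7, the two transfers should run one after the other.

Remark on the design:
- The free bis-Mannich base is kept on purpose.
- Dimethylamine is volatile and can be swept out of the hot solution.
- Both nucleophilic ring A carbons are blocked before any methide is released, which closes the usual methylene-bridging sink.
- Surplus boronic acid masks the 3-OH/4-C=O site in the flask, so no protecting-group step is needed.
- Thermal loss of dimethylamine from 7-hydroxy-8-(dimethylaminomethyl)chromones to give trappable methides is established chemistry, so only the boron trap is new.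

Assumption: in step 2 the intermediates carry boron on one or more oxygens in an undefined pattern, so they are listed as the boron-free compounds. The order C8 before C6 is chosen for drawing only, since either order gives the same product.

Step 1
Reactants: 1 kaempferol; 2 bis(dimethylamino)methane
Product: 4 6,8-bis(dimethylaminomethyl)kaempferol, via 8-(dimethylaminomethyl)kaempferol 3 (not isolated)
Conditions: 2 (3 equiv), 1,4-dioxane, 60 °C, under argon; product collected by crystallisation on cooling
Reagents that add atoms: bis(dimethylamino)methane, CN(C)CN(C)C
Why: Mannich aminomethylation with a preformed aminal: C8 and then C6 of ring A, each ortho or para to three oxygen donors (O1, O5, O7), should react far faster than C3'/C5' of ring B, whose lone phenol is drained by conjugation with the pyranone, and the absence of free formaldehyde together with the surplus of amine should suppress methylene bridging.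

Step 2
Reactants: 4 6,8-bis(dimethylaminomethyl)kaempferol; 5 2-methylprop-1-enylboronic acid
Product: 9 6,8-diprenylkaempferol, via C8 quinone methide 6 (not isolated), via 6-(dimethylaminomethyl)-8-prenylkaempferol 7 (not isolated), via C6 quinone methide 8 (not isolated)
Conditions: 5 (6 equiv), 1,4-dioxane (0.02 M), 95 °C, slow argon sweep; then MeOH, aq NH4Cl/EtOAc, co-evaporation with MeOH; Sephadex LH-20
Reagents that add atoms: 2-methylprop-1-enylboronic acid, CC(C)=CB(O)O
Why: Proposed new method: the boronic acid should esterify O7 and bind the neighbouring benzylic nitrogen, which turns NMe2 into a better leaving group, so that C–N heterolysis near 95 °C unveils the C8=CH2/C7=O ortho-quinone methide 6 with a four-coordinate boron already seated on its oxygen. The isobutenyl carbon then moves from boron to the methide terminus within a six-atom cyclic array (B, O7, C7, C8, CH2, C2''), rearomatising ring A to 7, and the same events at C6, through O7 once more or through O5, lead by way of 8 to the second C1''–C2'' bond. The closest known reaction types are the Petasis borono-Mannich reaction, which shows that alkenylboronic acids tolerate secondary amines in hot dioxane, and the conjugate addition of alkenyl- and arylboron reagents to ortho-quinone methides released from ortho-hydroxybenzyl amines, ethers or alcohols; what has not been shown is a twofold transfer to unsubstituted methide termini on a free flavonol. No ring is closed and no stereocentre is formed. The step needs C- rather than O- or N-alkylation and reaction on ring A only: adducts of the methide with amine, water or phenols form reversibly while alkenyl transfer is irreversible, only C6 and C8 carry a leaving group, and with both of these carbons substituted no ring A position is left to build methylene-bridged dimers. Surplus boronic acid should hold the 3-OH/4-C=O site as a labile chelate that guards the flavonol against oxidation, boron leaves the C4 carbonyl untouched, and the near-neutral medium should spare the new prenyl groups from chroman formation with O5 or O7.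

Compound list
1 | kaempferol (3,5,7,4'-tetrahydroxyflavone) | O=c1c(O)c(-c2ccc(O)cc2)oc2cc(O)cc(O)c12 | starting material
2 | bis(dimethylamino)methane (N,N,N',N'-tetramethylmethanediamine) | CN(C)CN(C)C | starting material
3 | 8-(dimethylaminomethyl)kaempferol | CN(C)Cc1c(O)cc(O)c2c(=O)c(O)c(-c3ccc(O)cc3)oc12 | intermediate
4 | 6,8-bis(dimethylaminomethyl)kaempferol | CN(C)Cc1c(O)c(CN(C)C)c2oc(-c3ccc(O)cc3)c(O)c(=O)c2c1O | intermediate
5 | 2-methylprop-1-enylboronic acid | CC(C)=CB(O)O | starting material
6 | C8 quinone methide: 6-(dimethylaminomethyl)-3,5-dihydroxy-2-(4-hydroxyphenyl)-8-methylidenechromene-4,7(8H)-dione | C=C1C(=O)C(CN(C)C)=C(O)C2=C1OC(c3ccc(O)cc3)=C(O)C2=O | intermediate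
7 | 6-(dimethylaminomethyl)-8-prenylkaempferol | CN(C)Cc1c(O)c(CC=C(C)C)c2oc(-c3ccc(O)cc3)c(O)c(=O)c2c1O | intermediate
8 | C6 quinone methide: 3,5-dihydroxy-2-(4-hydroxyphenyl)-6-methylidene-8-(3-methylbut-2-enyl)chromene-4,7(6H)-dione | C=C1C(=O)C(CC=C(C)C)=C2OC(c3ccc(O)cc3)=C(O)C(=O)C2=C1O | intermediate
9 | 6,8-diprenylkaempferol | CC(C)=CCc1c(O)c(CC=C(C)C)c2oc(-c3ccc(O)cc3)c(O)c(=O)c2c1O | target

Total step count: 2
Longest linear sequence: 2 steps

Steps most likely to fail
The route has only two steps. Step 2 is therefore entered twice, once for each of its two independent failure modes.

1. Step 2, loss of the methide before boron delivers. Alkenyl transfer may be slower than several competing processes: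
- [4+2] self-dimerisation of the methide;
- cycloaddition of the methide with prenyl alkenes already installed;
- departure of the whole CH2NMe2 unit by retro-Mannich cleavage, followed by its capture by the boronic acid in a Petasis reaction.

The fallback gives up the methide and forms the aryl–C1'' bonds by Stille coupling, all of it known chemistry. It sets out from 1. NIS (2 equiv) in DMF at 0 °C to room temperature should iodinate the two activated ring A carbons to give 6,8-diiodokaempferol F1. Ac2O in pyridine converts this into 3,5,7,4'-tetra-O-acetyl-6,8-diiodokaempferol F2. Coupling with tributyl(3-methylbut-2-enyl)stannane and Pd(PPh3)4 in DMF at 90 °C should give 3,5,7,4'-tetra-O-acetyl-6,8-diprenylkaempferol F3. Methanolysis with catalytic K2CO3 in MeOH at 0 °C under argon returns to the route at 9.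

2. Step 2, sluggish ionisation or stalling after one transfer. The primary C–N bonds may not break below the temperature at which the boronic acid or the flavonol decays. The second transfer may also stop because the first prenyl group crowds O7.

The fallback keeps the C1''–C2'' disconnection and reagent 5 but replaces thermal methide formation by palladium catalysis on a benzylic ester. It sets out from 4. Refluxing Ac2O with KOAc, the classical acetolysis of phenolic Mannich bases, should give 3,5,7,4'-tetra-O-acetyl-6,8-bis(acetoxymethyl)kaempferol F4. The next operation is Suzuki–Miyaura coupling of the two benzylic acetates with 5, using [Pd(C3H5)Cl]2, 1,5-bis(diphenylphosphino)pentane and K2CO3 in tert-amyl alcohol at 80 °C. This should give 3,5,7,4'-tetra-O-acetyl-6,8-diprenylkaempferol F3. Any aryl acetate lost on the way is removed in the next operation anyway. Methanolysis with catalytic K2CO3 in MeOH at 0 °C under argon returns to the route at 9.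

3. Step 1, incomplete or misdirected aminomethylation. The second aminomethylation may lag, so that the free C6 of 3 attacks methide leaking from another molecule and methylene bridges form. Alternatively, surplus aminal may begin to attack C3'/C5' of ring B.

The fallback brings in the two carbons at the aldehyde oxidation level, where bridging is impossible, and adds nitrogen separately. It sets out from 1. Twofold Duff formylation uses excess hexamethylenetetramine in CF3CO2H at 80 °C, followed by aq HCl. It should give 6,8-diformylkaempferol F5, because the remaining ring A carbon is meta to both carbonyl groups and still ortho or para to three oxygens. Reductive amination with Me2NH and NaBH(OAc)3 in THF at 0 °C to room temperature returns to the route at 4.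

Further compounds
F1 | step 2 | 6,8-diiodokaempferol | O=c1c(O)c(-c2ccc(O)cc2)oc2c(I)c(O)c(I)c(O)c12
F2 | step 2 | 3,5,7,4'-tetra-O-acetyl-6,8-diiodokaempferol | CC(=O)Oc1ccc(-c2oc3c(I)c(OC(C)=O)c(I)c(OC(C)=O)c3c(=O)c2OC(C)=O)cc1
F3 | step 2 | 3,5,7,4'-tetra-O-acetyl-6,8-diprenylkaempferol | CC(=O)Oc1ccc(-c2oc3c(CC=C(C)C)c(OC(C)=O)c(CC=C(C)C)c(OC(C)=O)c3c(=O)c2OC(C)=O)cc1
F4 | step 2 | 3,5,7,4'-tetra-O-acetyl-6,8-bis(acetoxymethyl)kaempferol | CC(=O)OCc1c(OC(C)=O)c(COC(C)=O)c2oc(-c3ccc(OC(C)=O)cc3)c(OC(C)=O)c(=O)c2c1OC(C)=O
F5 | step 1 | 6,8-diformylkaempferol | O=Cc1c(O)c(C=O)c2oc(-c3ccc(O)cc3)c(O)c(=O)c2c1O
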